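## Structural features

The target is a flavanone: ring A (benzene) is fused to the dihydropyranone ring C along C4a–C8a, and ring B is joined to C2 by the C2–C1' single bond. Ring A is substituted everywhere except C6: methoxy on C5, hydroxyl on C7, a ten-carbon chain on C8 (C1'' methylene, C2'' methine bearing an isopropenyl group, two methylenes, a tertiary carbinol), O1 on C8a and the C4 carbonyl on C4a; ring B carries methoxy on C2' and hydroxyl on C4'. The two stereocentres, C2 (S) and C2'' (R), are five bonds apart (C2–O1–C8a–C8–C1''–C2'') and cannot control one another, so each needs its own reagent or catalyst. Fragile points are the C2–O1 bond (β-elimination under base, easiest once the 4'-hydroxyl is free; ionisation under acid because ring B is doubly oxygenated), the isopropenyl group (acid can cyclise it onto the C7 oxygen), the tertiary alcohol, and the phloroglucinol-type ring A, which makes benzylic derivatives at C1'' ionise readily. The real difficulty is regiochemical: the oxygens on C7 and C8a, which flank C8, start out equivalent and must end up different, and the acyl carbon must enter at C4a and not at the electronically similar C6, while C2 has to be set in a reversible ring closure. The key step exploits the fact that C8a and C4a are adjacent ring A carbons carrying O1 and the C4 acyl group: this ortho oxygen/acyl pair is what results when a carboxylic acid adds across a C4a–C8a aryne, and the C5 methoxy group beside C4a polarises that aryne so that oxygen goes to C8a. A check of the structures used for this step shows silicon on C4a, triflate on C8a, the E acid, and the R descriptor at C2'' in precursor, product and target alike; nothing had to be corrected.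

## Logic of the disconnections

41 is first stripped only of protecting groups: the two aryl O–CH2OCH3 bonds and the tertiary O–Si bond of 40 are cut. This keeps every oxygen that could interfere with fluoride, base or organolithium chemistry masked to the end and lets one reagent remove all three groups. The forward step must use acid weak enough to spare the C2–O1 bond, the isopropenyl group and the tertiary alcohol.

40 is opened at O1–C2 to give 39. This is the polar retron of a flavanone (oxa-Michael); it removes ring C and the C2 stereocentre and leaves an enone with no stereochemical issue at that end. The forward closure must be catalyst-controlled, run under conditions where it does not reverse, and keep the 4'-oxygen protected.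

39 is cut at C8a–O1 and C4a–C4 into 32 and 35. An ortho oxygen/acyl pair is the pattern written by adding a carboxylic acid across an aryne, so both bonds come from one operation and no Friedel–Crafts acylation has to choose between C4a and C6. The molecule falls into a ring A piece carrying the whole side chain and a simple ring B acid. The forward step needs oxygen at C8a, acyl migration faster than protonation, and no free O–H or N–H; the acid is therefore used in excess as its dried cesium salt.

35 is cut at the Cα=Cβ bond and at the MOM ether, through 34 to 33. A Knoevenagel–Doebner condensation gives the E acid directly; the only demand is a phenol protecting group that survives pyridine and fluoride.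

32 is cut at the O–S bond, the C4a–Si bond and the carbamate C–O bond, through 30 and 26 to 25. Silicon must sit ortho to the oxygen that will leave; an O-carbamate on that oxygen is the group that both directs a base to C4a and can be exchanged for triflate in one flask. The forward metalation must favour C4a over C6 (flanked by the MOM ether) and tolerates no carbonyl, so the isopropenyl group must already be in place.

25 is cut at the O–allyl bond to 24. The C8a oxygen needs a temporary group that withstands hydride, enolate, peroxide, organolithium and ylide reagents and comes off under neutral conditions in the presence of the MOM ether, the silyl ether and the alkene.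

24 is cut at the C=CH2 bond (to 23), the C–CH3 bond (to 21) and the acyl–N bond (to 20). Treating the isopropenyl carbon as a former carboxyl carbon makes C2'' an α-carbon, which an auxiliary-controlled enolate alkylation can set. The forward steps must not enolise this centre.

20 is cut at C1''–C2'' into 9 and 18. This joins ring A to the chain and sets C2'' (R) in one reliable step. The demand is that the very electron-rich benzylic electrophile 18 be made without acid and used cold.

18 is traced through 16, 15, 14, 13 and 11 to 10 (C–Br, C–H of the carbinol, O–allyl, one O–MOM, C–CHO, two O–MOM). The two equivalent oxygens of 10 are differentiated at 13, where the formyl group chelates a Lewis acid and allows exactly one MOM group to be removed. A statistical mono-protection of a late, valuable symmetric resorcinol is thereby avoided.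

9 is cut at the N–acyl bond into 6 and 7, and 6 is traced through 3 to 1 (O–Si bond, then the C–CH3 bond at the ketone). The tertiary carbinol comes from a Grignard addition to the ketone of 1; the hydroxyl must be silylated before the enolate chemistry.

## Other disconnections considered

Alternative 1: Ring A is taken apart at C8–C8a and C6–C7 into 3-methoxycyclobut-2-en-1-one (A1) and the side-chain siloxyalkyne (A2). On heating, A1 would open to a vinylketene, add to the ynol ether by [2+2], and pass through four-electron opening, six-electron closure and tautomerisation to the resorcinol mono-silyl ether (A3), with C8a–OH free and the C7 oxygen silylated.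
- In its favour: the mechanism fixes every ring A substituent; the two oxygens flanking C8 emerge already differentiated, which is better than the chosen plan (steps 6, 7 and 14 are spent on this); and no electron-rich benzylic halide is needed, which is better than steps 9 and 10.
- Against it here: the benzannulation makes neither bond to ring C. A3 is the counterpart of 25, so the carbamate, silylation, triflation and aryne steps, or an acylation at C4a, would still follow. A2 needs an ester-to-ynolate homologation on the chiral chain, and A1 is labile.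
- Comparison: on structure it solves ring A but not the A–C junction; on mechanism it is a neutral pericyclic cascade against an anionic aryne process; on step economy it is about equal up to the A3/25 stage and no shorter overall. It could serve as a different entry to the chosen key step.

Alternative 2: Ring C is cut at O1–C2 and C3–C4 into the ring A salicylaldehyde (A4) and the ring B styrene (A5). A chiral phosphoric acid and trimethyl orthoformate would turn A4 into a C4-methoxy ortho-quinone methide paired with the chiral phosphate; inverse-demand [4+2] addition of A5 would give the 2,4-cis 4-methoxyflavan (A6).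
- In its favour: ring C closes and C2 is set in the same step, which is better than the chosen key step (no ring, no stereocentre); A5 is one step from a ring B aldehyde (equal); the route is convergent.
- Against it here: A6 is at the wrong oxidation level at C4, so hydrolysis of the benzylic ether and oxidation must follow through a C4 cation on an electron-rich ring. The acidic medium meets an isopropenyl group beside the free C8a hydroxyl of A4. Both partners are very electron-rich, so a stepwise cationic path could erode cis selectivity and enantioselectivity. A4 needs a formyl group at C4a, the same regiochemical problem as in the chosen plan (equal).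
- Comparison: step economy is about equal (two steps after the key step in both cases); stereocontrol is more direct in principle but less secure for this substitution pattern.

Alternative 3: Ring A is unravelled at C4a–C5 to an acylketene tethered to a preformed (2S)-2-aryl-2,3-dihydropyran-4-one, stored as the dioxinone (A7). Thermolysis would release acetone; C4a, the nucleophilic carbon of the vinylogous ester, would attack the ketene carbon C5, the six-membered ring would close, and enolisation would give the 5,7-dihydroxyflavanone (A8).
- In its favour: C2 is set early on a simple ring by well-established asymmetric hetero-Diels–Alder chemistry (equal or better in reliability than step 21); no arene regiochemistry arises, which is better than steps 6 and 16; the key step needs no reagent.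
- Against it here: A8 has both C5–OH and C7–OH free, while the target needs the chelated, less reactive C5 oxygen methylated and C7 free. That means protection of C7 and base-mediated methylation of a 5-hydroxyflavanone, conditions under which the C2–O1 bond can open. The assembly of A7 at C8 is long.
- Comparison: the mechanism is elegant and neutral, but the C5/C7 mismatch costs at least three steps and endangers C2, so the route would be longer and riskier at the end.

Key step: step 20

Assumption: the sense of induction of the cinchona amine–thiourea in step 21 is assigned by analogy; the quinidine-derived catalyst is written for the 2S series and its quinine-derived pseudoenantiomer is to be used if a model chalcone shows the opposite sense.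

## Route

Step 1
Reactants: 1 4-acetylbutyric acid (5-oxohexanoic acid)
Product: 3 6,6-dimethyltetrahydro-2H-pyran-2-one, via 5-hydroxy-5-methylhexanoic acid 2 (not isolated)
Conditions: MeMgBr (3.2 equiv), THF, 0 °C to rt; aq. HCl; TsOH (cat.), CH2Cl2, rt
Reagents that add atoms: methylmagnesium bromide, C[Mg]Br
Why: The carboxylate formed by the first equivalent is inert to the Grignard reagent, so only the ketone is attacked (Grignard addition); the tertiary δ-hydroxy acid 2 lactonises on acidification to a neutral, easily purified intermediate.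

Step 2
Reactants: 3 6,6-dimethyltetrahydro-2H-pyran-2-one
Product: 6 5-methyl-5-(triethylsilyloxy)hexanoic acid, via potassium 5-hydroxy-5-methylhexanoate 4 (not isolated), via triethylsilyl 5-methyl-5-(triethylsilyloxy)hexanoate 5 (not isolated)
Conditions: KOH, MeOH–H2O, rt, evaporate; Et3SiOTf, 2,6-lutidine, CH2Cl2, 0 °C; aq. NaHCO3, then pH 5 buffer
Reagents that add atoms: potassium hydroxide, [K+].[OH-]; triethylsilyl trifluoromethanesulfonate, CC[Si](CC)(CC)OS(=O)(=O)C(F)(F)F
Why: Saponification opens the lactone, the silyl triflate silylates both the carboxylate and the hindered tertiary alcohol, and only the silyl ester is hydrolysed on aqueous work-up because silyl esters are far more labile than tertiary silyl ethers.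

Step 3
Reactants: 6 5-methyl-5-(triethylsilyloxy)hexanoic acid; 7 (S)-4-benzyloxazolidin-2-one
Product: 9 (S)-4-benzyl-3-[5-methyl-5-(triethylsilyloxy)hexanoyl]oxazolidin-2-one, via mixed pivalic anhydride 8 (not isolated)
Conditions: t-BuCOCl, Et3N, THF, −20 °C; LiCl, 7, −20 °C to rt
Reagents that add atoms: none
Why: N-Acylation of the oxazolidinone through the mixed pivalic anhydride with LiCl and Et3N is the standard loading of this auxiliary; attack occurs at the less hindered, non-pivaloyl carbonyl.

Step 4
Reactants: 10 5-methoxyresorcinol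
Product: 11 1-methoxy-3,5-bis(methoxymethoxy)benzene
Conditions: MOMCl, i-Pr2NEt, CH2Cl2, 0 °C to rt
Reagents that add atoms: chloromethyl methyl ether, COCCl
Why: Williamson-type O-alkylation of both phenols gives acetal ethers that are stable to organolithiums and direct metalation.

Step 5
Reactants: 11 1-methoxy-3,5-bis(methoxymethoxy)benzene
Product: 13 4-methoxy-2,6-bis(methoxymethoxy)benzaldehyde, via 2-lithio arene 12 (not isolated)
Conditions: n-BuLi, TMEDA, THF, 0 °C; DMF, 0 °C to rt; aq. NH4Cl
Reagents that add atoms: N,N-dimethylformamide, CN(C)C=O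
Why: Directed ortho-metalation: the position between the two MOM ethers is the most acidic through double coordination, and the aryllithium 12 is formylated by DMF.

Step 6
Reactants: 13 4-methoxy-2,6-bis(methoxymethoxy)benzaldehyde
Product: 14 2-hydroxy-4-methoxy-6-(methoxymethoxy)benzaldehyde
Conditions: MgBr2·OEt2 (1.2 equiv), PhMe–Et2O, 0 °C to rt; aq. NH4Cl
Reagents that add atoms: none
Why: Chelation-assisted Lewis acid cleavage of an acetal ether ortho to a carbonyl group: MgBr2 binds the formyl oxygen and one flanking MOM oxygen, bromide removes that MOM group, and the resulting magnesium phenoxide chelate deactivates the aldehyde towards a second cleavage, so the two oxygens are differentiated without a statistical step.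

Step 7
Reactants: 14 2-hydroxy-4-methoxy-6-(methoxymethoxy)benzaldehyde
Product: 15 2-(allyloxy)-4-methoxy-6-(methoxymethoxy)benzaldehyde
Conditions: allyl bromide, K2CO3, DMF, rt
Reagents that add atoms: allyl bromide, C=CCBr
Why: Williamson etherification of the hydrogen-bonded phenol; the allyl group is inert to hydride, enolate, peroxide, organolithium and ylide reagents and is later removed under neutral conditions.

Step 8
Reactants: 15 2-(allyloxy)-4-methoxy-6-(methoxymethoxy)benzaldehyde
Product: 16 [2-(allyloxy)-4-methoxy-6-(methoxymethoxy)phenyl]methanol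
Conditions: NaBH4, MeOH, 0 °C
Reagents that add atoms: none
Why: Chemoselective hydride reduction of the aldehyde; allyl and MOM ethers are untouched.

Step 9
Reactants: 16 [2-(allyloxy)-4-methoxy-6-(methoxymethoxy)phenyl]methanol
Product: 18 2-(allyloxy)-4-methoxy-6-(methoxymethoxy)benzyl bromide, via benzylic mesylate 17 (not isolated)
Conditions: Ms2O, Et3N, THF, −20 °C; LiBr, −20 to 0 °C; used at once
Reagents that add atoms: lithium bromide, [Li+].[Br-]
Why: Activation of the benzylic alcohol as its mesylate and displacement by bromide under base avoids acid that would cleave the MOM ether; Ms2O replaces MsCl so that no benzylic chloride forms, and the electron-rich bromide is kept cold and used immediately.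

Step 10
Reactants: 9 (S)-4-benzyl-3-[5-methyl-5-(triethylsilyloxy)hexanoyl]oxazolidin-2-one; 18 2-(allyloxy)-4-methoxy-6-(methoxymethoxy)benzyl bromide
Product: 20 (S)-4-benzyl-3-[(2R)-2-{[2-(allyloxy)-4-methoxy-6-(methoxymethoxy)phenyl]methyl}-5-methyl-5-(triethylsilyloxy)hexanoyl]oxazolidin-2-one, via sodium Z-enolate 19 (not isolated)
Conditions: NaN(SiMe3)2, THF, −78 °C; then 18, −78 to −40 °C
Reagents that add atoms: none
Why: Evans alkylation: the chelated Z-enolate 19 is alkylated on the face opposite the C4 benzyl group of the auxiliary, which sets C2'' with the R configuration; the benzylic bromide is reactive enough at −78 °C.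

Step 11
Reactants: 20 (S)-4-benzyl-3-[(2R)-2-{[2-(allyloxy)-4-methoxy-6-(methoxymethoxy)phenyl]methyl}-5-methyl-5-(triethylsilyloxy)hexanoyl]oxazolidin-2-one
Product: 21 (2R)-2-{[2-(allyloxy)-4-methoxy-6-(methoxymethoxy)phenyl]methyl}-5-methyl-5-(triethylsilyloxy)hexanoic acid
Conditions: LiOH, H2O2, THF–H2O, 0 °C; aq. Na2SO3; dil. HCl to pH 4
Reagents that add atoms: hydrogen peroxide, OO
Why: Lithium hydroperoxide attacks the exocyclic carbonyl of the hindered imide selectively (auxiliary cleavage without epimerisation), and the auxiliary 7 is recovered.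

Step 12
Reactants: 21 (2R)-2-{[2-(allyloxy)-4-methoxy-6-(methoxymethoxy)phenyl]methyl}-5-methyl-5-(triethylsilyloxy)hexanoic acid
Product: 23 (3R)-3-{[2-(allyloxy)-4-methoxy-6-(methoxymethoxy)phenyl]methyl}-6-methyl-6-(triethylsilyloxy)heptan-2-one, via dilithium gem-diolate 22 (not isolated)
Conditions: MeLi (3 equiv), Et2O, 0 °C; inverse quench into cold aq. NH4Cl
Reagents that add atoms: methyllithium, [Li]C
Why: Addition of methyllithium to the lithium carboxylate gives the stable dilithium gem-diolate 22, which cannot add a second equivalent and collapses to the methyl ketone only on hydrolysis; the α-stereocentre is not enolised because no ketone exists before the quench.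

Step 13
Reactants: 23 (3R)-3-{[2-(allyloxy)-4-methoxy-6-(methoxymethoxy)phenyl]methyl}-6-methyl-6-(triethylsilyloxy)heptan-2-one
Product: 24 1-(allyloxy)-5-methoxy-3-(methoxymethoxy)-2-[(2R)-5-methyl-2-(prop-1-en-2-yl)-5-(triethylsilyloxy)hexyl]benzene
Conditions: Ph3PCH3Br, KOt-Bu, THF, 0 °C to rt
Reagents that add atoms: methyltriphenylphosphonium bromide, C[P+](c1ccccc1)(c1ccccc1)c1ccccc1.[Br-]
Why: Wittig methylenation converts the acetyl group into the isopropenyl group; the ylide is generated with a slight deficiency of base so that the α-stereocentre is not equilibrated.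

Step 14
Reactants: 24 1-(allyloxy)-5-methoxy-3-(methoxymethoxy)-2-[(2R)-5-methyl-2-(prop-1-en-2-yl)-5-(triethylsilyloxy)hexyl]benzene
Product: 25 5-methoxy-3-(methoxymethoxy)-2-[(2R)-5-methyl-2-(prop-1-en-2-yl)-5-(triethylsilyloxy)hexyl]phenol
Conditions: Pd(PPh3)4 (5 mol %), morpholine, THF, rt
Reagents that add atoms: none
Why: Zerovalent palladium ionises the allyl aryl ether to a π-allyl complex that is trapped by morpholine (Tsuji–Trost deallylation); the isopropenyl group, the MOM ether and the silyl ether are inert.

Step 15
Reactants: 25 5-methoxy-3-(methoxymethoxy)-2-[(2R)-5-methyl-2-(prop-1-en-2-yl)-5-(triethylsilyloxy)hexyl]phenol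
Product: 26 5-methoxy-3-(methoxymethoxy)-2-[(2R)-5-methyl-2-(prop-1-en-2-yl)-5-(triethylsilyloxy)hexyl]phenyl N-isopropylcarbamate
Conditions: i-PrNCO, Et3N (cat.), CH2Cl2, rt
Reagents that add atoms: isopropyl isocyanate, CC(C)N=C=O
Why: Base-catalysed addition of the phenol to the isocyanate gives the O-aryl N-isopropylcarbamate, a directing group that can later be removed under mild amine conditions.

Step 16
Reactants: 26 5-methoxy-3-(methoxymethoxy)-2-[(2R)-5-methyl-2-(prop-1-en-2-yl)-5-(triethylsilyloxy)hexyl]phenyl N-isopropylcarbamate
Product: 30 5-methoxy-3-(methoxymethoxy)-2-[(2R)-5-methyl-2-(prop-1-en-2-yl)-5-(triethylsilyloxy)hexyl]-6-(trimethylsilyl)phenyl N-isopropylcarbamate, via N-silyl carbamate 27 (not isolated), via ortho-lithiated N-silyl carbamate 28 (not isolated), via C-silyl N-silyl carbamate 29 (not isolated)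
Conditions: t-BuMe2SiOTf, TMEDA, Et2O, 0 °C to rt; n-BuLi, TMEDA, −78 °C; Me3SiCl, −78 °C to rt; aq. NaHSO4 (brief, 0 °C)
Reagents that add atoms: chlorotrimethylsilane, C[Si](C)(C)Cl
Why: Directed ortho-metalation: in situ N-silylation masks the N–H, the carbamate then directs lithiation to its only free ortho position, C4a, which the C5 methoxy group acidifies further, and the aryllithium 28 is silylated; the carbamate is a stronger director than the MOM ether that flanks C6.

Step 17
Reactants: 30 5-methoxy-3-(methoxymethoxy)-2-[(2R)-5-methyl-2-(prop-1-en-2-yl)-5-(triethylsilyloxy)hexyl]-6-(trimethylsilyl)phenyl N-isopropylcarbamate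
Product: 32 5-methoxy-3-(methoxymethoxy)-2-[(2R)-5-methyl-2-(prop-1-en-2-yl)-5-(triethylsilyloxy)hexyl]-6-(trimethylsilyl)phenyl trifluoromethanesulfonate, via ortho-silyl phenol 31 (not isolated)
Conditions: Et2NH, DBU, MeCN, 40 °C; then PhNTf2, rt
Reagents that add atoms: N-phenylbis(trifluoromethanesulfonimide), O=S(=O)(N(c1ccccc1)S(=O)(=O)C(F)(F)F)C(F)(F)F
Why: DBU deprotonates the carbamate N–H and the phenoxide is expelled by an E1cB process while Et2NH traps the isocyanate as a urea; the phenoxide of 31 is triflated in the same flask, giving the fluoride-activated aryne precursor with silicon on C4a and triflate on C8a.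

Step 18
Reactants: 33 4-hydroxy-2-methoxybenzaldehyde
Product: 34 2-methoxy-4-(methoxymethoxy)benzaldehyde
Conditions: MOMCl, i-Pr2NEt, CH2Cl2, 0 °C to rt
Reagents that add atoms: chloromethyl methyl ether, COCCl
Why: MOM protection of the ring B phenol, which would otherwise add to the aryne and, after cyclisation, promote ring opening of the flavanone.

Step 19
Reactants: 34 2-methoxy-4-(methoxymethoxy)benzaldehyde
Product: 35 (E)-3-[2-methoxy-4-(methoxymethoxy)phenyl]prop-2-enoic acid
Conditions: CH2(CO2H)2, pyridine, piperidine (cat.), 90 °C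
Reagents that add atoms: malonic acid, O=C(O)CC(=O)O
Why: Knoevenagel–Doebner condensation with decarboxylation gives the E-cinnamic acid; the MOM ether is stable in the pyridine-buffered medium.

Step 20
Reactants: 32 5-methoxy-3-(methoxymethoxy)-2-[(2R)-5-methyl-2-(prop-1-en-2-yl)-5-(triethylsilyloxy)hexyl]-6-(trimethylsilyl)phenyl trifluoromethanesulfonate; 35 (E)-3-[2-methoxy-4-(methoxymethoxy)phenyl]prop-2-enoic acid
Product: 39 (E)-1-{2-hydroxy-6-methoxy-4-(methoxymethoxy)-3-[(2R)-5-methyl-2-(prop-1-en-2-yl)-5-(triethylsilyloxy)hexyl]phenyl}-3-[2-methoxy-4-(methoxymethoxy)phenyl]prop-2-en-1-one, via cesium cinnamate 36 (not isolated), via aryne 37 (not isolated), via C4a aryl anion 38 (not isolated)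
Conditions: 35 (2 equiv), Cs2CO3 (1 equiv), MeOH, rt, then dried (PhMe azeotrope); 32 (1 equiv), CsF (3 equiv), 18-crown-6, THF, sealed tube, 90 °C; AcOH, 0 °C
Reagents that add atoms: none
Why: Fluoride attacks silicon on C4a and triflate leaves from C8a to give aryne 37; the carboxylate oxygen of 36 adds to C8a and the resulting C4a aryl anion 38 attacks its own ester carbonyl through a four-membered transition state that opens to the ortho-acyl phenoxide, so the aryne has formally inserted into the O–C(=O) bond and the C8a–O and C4a–C4 bonds are both formed. The closest known reaction type is the fluoride-induced addition of carboxylic acids to arynes from 2-(trimethylsilyl)aryl triflates with O-to-C acyl migration, which gives ortho-hydroxyaryl ketones and is known for α,β-unsaturated acids. No ring is closed and no stereocentre is created; C2'' is untouched and the E alkene is retained. The selectivity needed is regiochemical (oxygen on C8a, not C4a): the C5 methoxy group is inductively withdrawing and distorts the aryne so that C8a is the more electrophilic terminus and the negative charge develops on C4a beside the methoxy group, an effect expected to outweigh the shielding of C8a by the C8 side chain. Acyl migration must also beat protonation of 38, which is why the acid is used as its dried cesium salt in excess in a solvent without acidic C–H bonds; the excess carboxylate likewise competes with any intramolecular ene trapping of 37 by the isopropenyl group. The MOM ethers, the tertiary silyl ether and the methyl ether carry no acidic hydrogen and should be inert to CsF. Material that closes to the flavanone without stereocontrol under the basic conditions is reopened to 39 by brief treatment with KOH in EtOH and cold acidification.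

Step 21
Reactants: 39 (E)-1-{2-hydroxy-6-methoxy-4-(methoxymethoxy)-3-[(2R)-5-methyl-2-(prop-1-en-2-yl)-5-(triethylsilyloxy)hexyl]phenyl}-3-[2-methoxy-4-(methoxymethoxy)phenyl]prop-2-en-1-one
Product: 40 (2S)-5-methoxy-7-(methoxymethoxy)-2-[2-methoxy-4-(methoxymethoxy)phenyl]-8-[(2R)-5-methyl-2-(prop-1-en-2-yl)-5-(triethylsilyloxy)hexyl]chroman-4-one
Conditions: 1-[3,5-bis(trifluoromethyl)phenyl]-3-(9-deoxy-epi-quinidin-9-yl)thiourea (20 mol %), PhMe, −20 °C
Reagents that add atoms: none
Why: Intramolecular oxa-Michael addition (6-endo-trig) under bifunctional cinchona amine–thiourea catalysis: the thiourea binds the enone carbonyl and the quinuclidine activates the C8a phenol, so the catalyst alone decides which face of C2 is attacked and sets the S configuration; the remote C2'' centre exerts no control, and the low temperature and the protected 4'-oxygen suppress reversible ring opening.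

Step 22
Reactants: 40 (2S)-5-methoxy-7-(methoxymethoxy)-2-[2-methoxy-4-(methoxymethoxy)phenyl]-8-[(2R)-5-methyl-2-(prop-1-en-2-yl)-5-(triethylsilyloxy)hexyl]chroman-4-one
Product: 41 (2S)-7-hydroxy-2-(4-hydroxy-2-methoxyphenyl)-8-[(2R)-5-hydroxy-5-methyl-2-(prop-1-en-2-yl)hexyl]-5-methoxychroman-4-one
Conditions: aq. HCl (3 M)–MeOH (1:5), 0 °C to rt
Reagents that add atoms: none
Why: Acid-catalysed acetal cleavage of the two aryl MOM ethers and solvolysis of the tertiary triethylsilyl ether in one operation; dilute acid at or below room temperature should leave the C2–O1 bond (no base, hence no E1cB opening), the isopropenyl group and the tertiary alcohol intact.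

## Compound list

1 | 4-acetylbutyric acid (5-oxohexanoic acid) | CC(=O)CCCC(=O)O | starting material
2 | 5-hydroxy-5-methylhexanoic acid | CC(C)(O)CCCC(=O)O | intermediate
3 | 6,6-dimethyltetrahydro-2H-pyran-2-one | CC1(C)CCCC(=O)O1 | intermediate
4 | potassium 5-hydroxy-5-methylhexanoate | CC(C)(O)CCCC(=O)[O-].[K+] | intermediate
5 | triethylsilyl 5-methyl-5-(triethylsilyloxy)hexanoate | CC[Si](CC)(CC)OC(C)(C)CCCC(=O)O[Si](CC)(CC)CC | intermediate
6 | 5-methyl-5-(triethylsilyloxy)hexanoic acid | CC[Si](CC)(CC)OC(C)(C)CCCC(=O)O | intermediate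
7 | (S)-4-benzyloxazolidin-2-one | O=C1N[C@@H](Cc2ccccc2)CO1 | starting material
8 | 5-methyl-5-(triethylsilyloxy)hexanoic pivalic anhydride | CC[Si](CC)(CC)OC(C)(C)CCCC(=O)OC(=O)C(C)(C)C | intermediate
9 | (S)-4-benzyl-3-[5-methyl-5-(triethylsilyloxy)hexanoyl]oxazolidin-2-one | CC[Si](CC)(CC)OC(C)(C)CCCC(=O)N1C(=O)OC[C@@H]1Cc1ccccc1 | intermediate
10 | 5-methoxyresorcinol | COc1cc(O)cc(O)c1 | starting material
11 | 1-methoxy-3,5-bis(methoxymethoxy)benzene | COCOc1cc(OC)cc(OCOC)c1 | intermediate
12 | [4-methoxy-2,6-bis(methoxymethoxy)phenyl]lithium | [Li]c1c(OCOC)cc(OC)cc1OCOC | intermediate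
13 | 4-methoxy-2,6-bis(methoxymethoxy)benzaldehyde | O=Cc1c(OCOC)cc(OC)cc1OCOC | intermediate
14 | 2-hydroxy-4-methoxy-6-(methoxymethoxy)benzaldehyde | O=Cc1c(OCOC)cc(OC)cc1O | intermediate
15 | 2-(allyloxy)-4-methoxy-6-(methoxymethoxy)benzaldehyde | O=Cc1c(OCOC)cc(OC)cc1OCC=C | intermediate
16 | [2-(allyloxy)-4-methoxy-6-(methoxymethoxy)phenyl]methanol | OCc1c(OCOC)cc(OC)cc1OCC=C | intermediate
17 | 2-(allyloxy)-4-methoxy-6-(methoxymethoxy)benzyl methanesulfonate | CS(=O)(=O)OCc1c(OCOC)cc(OC)cc1OCC=C | intermediate
18 | 2-(allyloxy)-4-methoxy-6-(methoxymethoxy)benzyl bromide | BrCc1c(OCOC)cc(OC)cc1OCC=C | intermediate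
19 | sodium (Z)-enolate of 9 | CC[Si](CC)(CC)OC(C)(C)CC/C=C(\[O-])N1C(=O)OC[C@@H]1Cc1ccccc1.[Na+] | intermediate
20 | (S)-4-benzyl-3-[(2R)-2-{[2-(allyloxy)-4-methoxy-6-(methoxymethoxy)phenyl]methyl}-5-methyl-5-(triethylsilyloxy)hexanoyl]oxazolidin-2-one | O=C([C@H](CCC(C)(C)O[Si](CC)(CC)CC)Cc1c(OCOC)cc(OC)cc1OCC=C)N1C(=O)OC[C@@H]1Cc1ccccc1 | intermediate
21 | (2R)-2-{[2-(allyloxy)-4-methoxy-6-(methoxymethoxy)phenyl]methyl}-5-methyl-5-(triethylsilyloxy)hexanoic acid | O=C(O)[C@H](CCC(C)(C)O[Si](CC)(CC)CC)Cc1c(OCOC)cc(OC)cc1OCC=C | intermediate
22 | dilithium gem-diolate from 21 and methyllithium | [Li+].[Li+].CC([O-])([O-])[C@H](CCC(C)(C)O[Si](CC)(CC)CC)Cc1c(OCOC)cc(OC)cc1OCC=C | intermediate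
23 | (3R)-3-{[2-(allyloxy)-4-methoxy-6-(methoxymethoxy)phenyl]methyl}-6-methyl-6-(triethylsilyloxy)heptan-2-one | CC(=O)[C@H](CCC(C)(C)O[Si](CC)(CC)CC)Cc1c(OCOC)cc(OC)cc1OCC=C | intermediate
24 | 1-(allyloxy)-5-methoxy-3-(methoxymethoxy)-2-[(2R)-5-methyl-2-(prop-1-en-2-yl)-5-(triethylsilyloxy)hexyl]benzene | C=C(C)[C@H](CCC(C)(C)O[Si](CC)(CC)CC)Cc1c(OCOC)cc(OC)cc1OCC=C | intermediate
25 | 5-methoxy-3-(methoxymethoxy)-2-[(2R)-5-methyl-2-(prop-1-en-2-yl)-5-(triethylsilyloxy)hexyl]phenol | C=C(C)[C@H](CCC(C)(C)O[Si](CC)(CC)CC)Cc1c(OCOC)cc(OC)cc1O | intermediate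
26 | N-isopropylcarbamate of phenol 25 | C=C(C)[C@H](CCC(C)(C)O[Si](CC)(CC)CC)Cc1c(OCOC)cc(OC)cc1OC(=O)NC(C)C | intermediate
27 | N-(tert-butyldimethylsilyl) derivative of carbamate 26 | C=C(C)[C@H](CCC(C)(C)O[Si](CC)(CC)CC)Cc1c(OCOC)cc(OC)cc1OC(=O)N(C(C)C)[Si](C)(C)C(C)(C)C | intermediate
28 | C4a-lithio derivative of 27 | C=C(C)[C@H](CCC(C)(C)O[Si](CC)(CC)CC)Cc1c(OCOC)cc(OC)c([Li])c1OC(=O)N(C(C)C)[Si](C)(C)C(C)(C)C | intermediate
29 | C4a-trimethylsilyl derivative of 27 | C=C(C)[C@H](CCC(C)(C)O[Si](CC)(CC)CC)Cc1c(OCOC)cc(OC)c([Si](C)(C)C)c1OC(=O)N(C(C)C)[Si](C)(C)C(C)(C)C | intermediate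
30 | 5-methoxy-3-(methoxymethoxy)-2-[(2R)-5-methyl-2-(prop-1-en-2-yl)-5-(triethylsilyloxy)hexyl]-6-(trimethylsilyl)phenyl N-isopropylcarbamate | C=C(C)[C@H](CCC(C)(C)O[Si](CC)(CC)CC)Cc1c(OCOC)cc(OC)c([Si](C)(C)C)c1OC(=O)NC(C)C | intermediate
31 | 5-methoxy-3-(methoxymethoxy)-2-[(2R)-5-methyl-2-(prop-1-en-2-yl)-5-(triethylsilyloxy)hexyl]-6-(trimethylsilyl)phenol | C=C(C)[C@H](CCC(C)(C)O[Si](CC)(CC)CC)Cc1c(OCOC)cc(OC)c([Si](C)(C)C)c1O | intermediate
32 | 5-methoxy-3-(methoxymethoxy)-2-[(2R)-5-methyl-2-(prop-1-en-2-yl)-5-(triethylsilyloxy)hexyl]-6-(trimethylsilyl)phenyl trifluoromethanesulfonate | C=C(C)[C@H](CCC(C)(C)O[Si](CC)(CC)CC)Cc1c(OCOC)cc(OC)c([Si](C)(C)C)c1OS(=O)(=O)C(F)(F)F | intermediate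
33 | 4-hydroxy-2-methoxybenzaldehyde | COc1cc(O)ccc1C=O | starting material
34 | 2-methoxy-4-(methoxymethoxy)benzaldehyde | COCOc1ccc(C=O)c(OC)c1 | intermediate
35 | (E)-3-[2-methoxy-4-(methoxymethoxy)phenyl]prop-2-enoic acid | COCOc1ccc(/C=C/C(=O)O)c(OC)c1 | intermediate
36 | cesium (E)-3-[2-methoxy-4-(methoxymethoxy)phenyl]prop-2-enoate | COCOc1ccc(/C=C/C(=O)[O-])c(OC)c1.[Cs+] | intermediate
37 | C4a–C8a aryne of ring A (3-methoxy-5-(methoxymethoxy)-6-alkylbenzyne) | C=C(C)[C@H](CCC(C)(C)O[Si](CC)(CC)CC)CC1=C(OCOC)C=C(OC)C#C1 | intermediate
38 | C4a-cesio aryl cinnamate (carboxylate adduct of 37) | C=C(C)[C@H](CCC(C)(C)O[Si](CC)(CC)CC)Cc1c(OCOC)cc(OC)c([Cs])c1OC(=O)/C=C/c1ccc(OCOC)cc1OC | intermediate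
39 | (E)-1-{2-hydroxy-6-methoxy-4-(methoxymethoxy)-3-[(2R)-5-methyl-2-(prop-1-en-2-yl)-5-(triethylsilyloxy)hexyl]phenyl}-3-[2-methoxy-4-(methoxymethoxy)phenyl]prop-2-en-1-one | C=C(C)[C@H](CCC(C)(C)O[Si](CC)(CC)CC)Cc1c(OCOC)cc(OC)c(C(=O)/C=C/c2ccc(OCOC)cc2OC)c1O | intermediate
40 | (2S)-5-methoxy-7-(methoxymethoxy)-2-[2-methoxy-4-(methoxymethoxy)phenyl]-8-[(2R)-5-methyl-2-(prop-1-en-2-yl)-5-(triethylsilyloxy)hexyl]chroman-4-one | C=C(C)[C@H](CCC(C)(C)O[Si](CC)(CC)CC)Cc1c(OCOC)cc(OC)c2c1O[C@H](c1ccc(OCOC)cc1OC)CC2=O | intermediate
41 | (2S)-7-hydroxy-2-(4-hydroxy-2-methoxyphenyl)-8-[(2R)-5-hydroxy-5-methyl-2-(prop-1-en-2-yl)hexyl]-5-methoxychroman-4-one | C=C(C)[C@H](CCC(C)(C)O)Cc1c(O)cc(OC)c2c1O[C@H](c1ccc(O)cc1OC)CC2=O | target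

## Step count and least certain steps

Total step count: 22. Longest linear sequence: 17 steps (steps 4–17 and 20–22, from 10).

Step 20 (key step). The likely failures are protonation of the C4a aryl anion before acyl migration (leaving the O-aryl ester), addition of the carboxylate at C4a because the C8 side chain shields C8a, and ene trapping of the aryne by the neighbouring isopropenyl group. Fallback, from 26 to 39, by polar acylation and aldol condensation: 26 is N-silylated and ortho-lithiated as in step 16 and quenched with N-methoxy-N-methylacetamide to give the C4a-acetyl carbamate F1. Et2NH and DBU release the 2'-hydroxyacetophenone F2. Claisen–Schmidt condensation of F2 with 34 (KOH, EtOH, rt) gives 39.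

Step 21. The likely failure is poor facial selectivity, or its erosion by reversible ring opening under the amine catalyst, which would give a mixture of C2 epimers (diastereomers because of C2''). Fallback, from 39 to 40, by resolution instead of asymmetric catalysis: 39 is closed without control (NaOAc, EtOH, reflux) to the C2-epimeric flavanone mixture F3. Transfer hydrogenation with the enantiomer of RuCl(p-cymene)(TsDPEN) matched to the 2R epimer (HCO2H–Et3N) reduces that epimer to the cis-flavan-4-ol F4. The unreduced ketone 40 is separated from the alcohol by chromatography.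

Step 16. The likely failure is competing lithiation at C6, which lies between the MOM ether and the methoxy group, or lateral lithiation at C1''; either gives regioisomeric silanes. Fallback, from 26 to 41, by non-selective silylation with a traceless extra silyl group: 26 is lithiated and silylated at both C4a and C6 (excess n-BuLi/TMEDA after N-silylation, Me3SiCl) to give the bis-silyl carbamate F5. Cleavage and triflation as in step 17 give the bis-silyl triflate F6. Only the C4a silicon has a leaving group beside it, so the same aryne chemistry as in step 20 gives the C6-silylated chalcone F7, and closure as in step 21 gives the C6-silylated flavanone F8. The acid of step 22 removes the C6 silyl group by ipso-protonation of this very electron-rich position, together with the MOM and silyl ether groups, giving 41.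

Step 10 (with step 9). The likely failure is ionisation and self-condensation of the 2,4,6-trioxygenated benzylic bromide before C-alkylation, or slow alkylation by the doubly ortho-substituted electrophile at the temperature the enolate tolerates. Fallback, from 6 and 15 to 21, by aldol addition and deoxygenation, with no benzylic halide: 6 is loaded on (R)-4-benzyloxazolidin-2-one (conditions of step 3) to give the enantiomeric imide F9; the auxiliary is changed because the boron aldol attacks the enolate face opposite to that of the alkylation. A syn-selective boron aldol addition to 15 (n-Bu2BOTf, Et3N, CH2Cl2, −78 to 0 °C) gives the syn-aldol adduct F10. Ionic reduction of its readily ionised benzylic hydroxyl (Et3SiH, BF3·OEt2, CH2Cl2, −78 °C) gives the deoxygenated imide F11. LiOH/H2O2 cleavage of F11 gives 21.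

Step 6. The likely failure is loss of both MOM groups, or no cleavage, if chelation does not discriminate well enough. Fallback, from 13 to 15, by full deprotection and hydrogen-bond-controlled mono-alkylation: 13 is fully deprotected (HCl, MeOH) to 2,6-dihydroxy-4-methoxybenzaldehyde F12. One equivalent of allyl bromide with K2CO3 in acetone alkylates only one hydroxyl, the other being tied to the formyl group, to give 2-(allyloxy)-6-hydroxy-4-methoxybenzaldehyde F13. MOMCl and i-Pr2NEt convert F13 into 15.

Step 22. The likely failure is acid-induced cyclisation of the isopropenyl group onto the freed C7 hydroxyl, ionisation at C2 with epimerisation, or solvolysis of the tertiary alcohol, if the second MOM group needs long acid exposure. Fallback, from 40 to 41, in two non-protic stages: Me3SiOTf with 2,2'-bipyridyl (CH2Cl2, 0 °C, then water) exchanges the aryl MOM ethers for labile silyl ethers and gives the bis-phenol with the tertiary silyl ether intact, F14. Pyridine-buffered HF·pyridine in THF at 0 °C then removes the triethylsilyl group to give 41.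

## Further compounds

F1 | step 20 | 6-acetyl-5-methoxy-3-(methoxymethoxy)-2-[(2R)-5-methyl-2-(prop-1-en-2-yl)-5-(triethylsilyloxy)hexyl]phenyl N-isopropylcarbamate | C=C(C)[C@H](CCC(C)(C)O[Si](CC)(CC)CC)Cc1c(OCOC)cc(OC)c(C(C)=O)c1OC(=O)NC(C)C
F2 | step 20 | 1-{2-hydroxy-6-methoxy-4-(methoxymethoxy)-3-[(2R)-5-methyl-2-(prop-1-en-2-yl)-5-(triethylsilyloxy)hexyl]phenyl}ethan-1-one | C=C(C)[C@H](CCC(C)(C)O[Si](CC)(CC)CC)Cc1c(OCOC)cc(OC)c(C(C)=O)c1O
F3 | step 21 | C2-epimeric mixture of flavanone 40 (2RS, 2''R) | C=C(C)[C@H](CCC(C)(C)O[Si](CC)(CC)CC)Cc1c(OCOC)cc(OC)c2c1OC(c1ccc(OCOC)cc1OC)CC2=O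
F4 | step 21 | (2R,4R)-cis-flavan-4-ol from the 2R epimer | C=C(C)[C@H](CCC(C)(C)O[Si](CC)(CC)CC)Cc1c(OCOC)cc(OC)c2c1O[C@@H](c1ccc(OCOC)cc1OC)C[C@H]2O
F5 | step 16 | 4,6-bis(trimethylsilyl) analogue of carbamate 30 (silicon on C4a and C6) | C=C(C)[C@H](CCC(C)(C)O[Si](CC)(CC)CC)Cc1c(OCOC)c([Si](C)(C)C)c(OC)c([Si](C)(C)C)c1OC(=O)NC(C)C
F6 | step 16 | 4,6-bis(trimethylsilyl) analogue of triflate 32 | C=C(C)[C@H](CCC(C)(C)O[Si](CC)(CC)CC)Cc1c(OCOC)c([Si](C)(C)C)c(OC)c([Si](C)(C)C)c1OS(=O)(=O)C(F)(F)F
F7 | step 16 | C6-trimethylsilyl analogue of chalcone 39 | C=C(C)[C@H](CCC(C)(C)O[Si](CC)(CC)CC)Cc1c(OCOC)c([Si](C)(C)C)c(OC)c(C(=O)/C=C/c2ccc(OCOC)cc2OC)c1O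
F8 | step 16 | C6-trimethylsilyl analogue of flavanone 40 | C=C(C)[C@H](CCC(C)(C)O[Si](CC)(CC)CC)Cc1c(OCOC)c([Si](C)(C)C)c(OC)c2c1O[C@H](c1ccc(OCOC)cc1OC)CC2=O
F9 | step 10 | (R)-4-benzyl-3-[5-methyl-5-(triethylsilyloxy)hexanoyl]oxazolidin-2-one | CC[Si](CC)(CC)OC(C)(C)CCCC(=O)N1C(=O)OC[C@H]1Cc1ccccc1
F10 | step 10 | (R)-4-benzyl-3-[(2R)-2-{(R)-[2-(allyloxy)-4-methoxy-6-(methoxymethoxy)phenyl](hydroxy)methyl}-5-methyl-5-(triethylsilyloxy)hexanoyl]oxazolidin-2-one | O=C([C@H](CCC(C)(C)O[Si](CC)(CC)CC)[C@@H](O)c1c(OCOC)cc(OC)cc1OCC=C)N1C(=O)OC[C@H]1Cc1ccccc1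
F11 | step 10 | (R)-4-benzyl-3-[(2R)-2-{[2-(allyloxy)-4-methoxy-6-(methoxymethoxy)phenyl]methyl}-5-methyl-5-(triethylsilyloxy)hexanoyl]oxazolidin-2-one | O=C([C@H](CCC(C)(C)O[Si](CC)(CC)CC)Cc1c(OCOC)cc(OC)cc1OCC=C)N1C(=O)OC[C@H]1Cc1ccccc1
F12 | step 6 | 2,6-dihydroxy-4-methoxybenzaldehyde | O=Cc1c(O)cc(OC)cc1O
F13 | step 6 | 2-(allyloxy)-6-hydroxy-4-methoxybenzaldehyde | O=Cc1c(O)cc(OC)cc1OCC=C
F14 | step 22 | (2S)-7-hydroxy-2-(4-hydroxy-2-methoxyphenyl)-5-methoxy-8-[(2R)-5-methyl-2-(prop-1-en-2-yl)-5-(triethylsilyloxy)hexyl]chroman-4-one | C=C(C)[C@H](CCC(C)(C)O[Si](CC)(CC)CC)Cc1c(O)cc(OC)c2c1O[C@H](c1ccc(O)cc1OC)CC2=O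
A1 | alternative 1 | 3-methoxycyclobut-2-en-1-one | COC1=CC(=O)C1
A2 | alternative 1 | triisopropylsilyl ynol ether of the side chain, (4R)-7-methyl-4-(prop-1-en-2-yl)-7-(triethylsilyloxy)-1-(triisopropylsilyloxy)oct-1-yne | C=C(C)[C@H](CCC(C)(C)O[Si](CC)(CC)CC)CC#CO[Si](C(C)C)(C(C)C)C(C)C
A3 | alternative 1 | 2-alkyl-5-methoxyresorcinol mono-triisopropylsilyl ether | C=C(C)[C@H](CCC(C)(C)O[Si](CC)(CC)CC)Cc1c(O)cc(OC)cc1O[Si](C(C)C)(C(C)C)C(C)C
A4 | alternative 2 | ring A salicylaldehyde, 2-hydroxy-3-[(2R)-5-hydroxy-5-methyl-2-(prop-1-en-2-yl)hexyl]-6-methoxy-4-(methoxymethoxy)benzaldehyde | C=C(C)[C@H](CCC(C)(C)O)Cc1c(OCOC)cc(OC)c(C=O)c1O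
A5 | alternative 2 | 2-methoxy-4-(methoxymethoxy)styrene | C=Cc1ccc(OCOC)cc1OC
A6 | alternative 2 | (2S,4S)-cis-4-methoxyflavan with the complete substitution pattern | C=C(C)[C@H](CCC(C)(C)O)Cc1c(OCOC)cc(OC)c2c1O[C@H](c1ccc(OCOC)cc1OC)C[C@@H]2OC
A7 | alternative 3 | dioxinone tethered at C8 to the (2S)-2-aryl-2,3-dihydropyran-4-one (mixture of C8 epimers) | C=C(C)[C@H](CCC(C)(C)O[Si](CC)(CC)CC)CC(C1=CC(=O)OC(C)(C)O1)C1=CC(=O)C[C@@H](c2ccc(OCOC)cc2OC)O1
A8 | alternative 3 | (2S)-5,7-dihydroxy-8-alkylflavanone with the 4'-MOM ether and silylated side chain | C=C(C)[C@H](CCC(C)(C)O[Si](CC)(CC)CC)Cc1c(O)cc(O)c2c1O[C@H](c1ccc(OCOC)cc1OC)CC2=O
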